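## Retrosynthetic overview

1. The side chain is counted C1′ (ring-bound CH2) to C32′. The last move releases the quinone from its 1,4-dimethoxynaphthalene form. No ring is formed in the route: the naphthalene bicycle is bought as menadione and only masked and unmasked.
2. Key disconnection C13′–C14′. The left half is a redox-active ester one carboxyl carbon longer (lost as CO2). The right half is a terminal alkyne one methyl group shorter. One pot does methylmetalation of the alkyne, Al→Zn exchange and nickel-catalysed radical decarboxylative alkenylation.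
3. Enabling feature: C14′=C15′ is an E-trisubstituted olefin with only H on C14′ and CH3 on C15′, which equals a terminal alkyne plus syn Me–metal. C13′ is an unactivated CH2 two carbons from the C11′ methyl stereocentre, the α-carbon of the acid left when the isopropylidene end of a citronellyl unit is cleaved. The next π-bond (C2′=C3′) is too remote for radical cyclisation.
4. Left half: C1′–C2′ by alkyne methylalumination/nickel coupling with a chloromethylnaphthalene, and C8′–C9′ by decarboxylative alkyl–alkyl coupling. C7′ comes from (R)-β-butyrolactone (inversion) and C11′ from (S)-citronellyl bromide.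
5. Right half: C16′–C17′ by propargylation of geranyl bromide, then allylic oxidation at C24′. C24′–C25′ follows by copper-catalysed allyl–alkyl coupling with the Grignard reagent of hydrogenated (S)-citronellyl bromide (C27′).

Key step: step 17

Assumption: the commercial chiral-pool reagents are taken to be of high enantiomeric purity. The carboxyl carbon of the left half that leaves in step 17 is called C(x).

## Route

Step 1
Reactants: 1 menadione (2-methylnaphthalene-1,4-dione)
Product: 3 1,4-dimethoxy-2-methylnaphthalene, via menadiol 2 (not isolated)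
Conditions: Na2S2O4, Bu4NBr (cat.), THF/H2O, rt; then aq KOH, Me2SO4, rt
Reagents that add atoms: dimethyl sulfate, COS(=O)(=O)OC
Why: One-pot reductive methylation, in which dithionite reduces the quinone to the hydroquinone and both phenoxides undergo Williamson O-methylation, masks the redox-active ring for all later organometallic and radical steps.

Step 2
Reactants: 3 1,4-dimethoxy-2-methylnaphthalene
Product: 4 2-(chloromethyl)-1,4-dimethoxy-3-methylnaphthalene
Conditions: paraformaldehyde, conc. aq HCl, AcOH, rt to 40 °C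
Reagents that add atoms: formaldehyde (as paraformaldehyde), C=O; hydrogen chloride, Cl
Why: Blanc chloromethylation can only strike C3, the single free position of the dialkoxy-activated ring, and installs C1′ as a benzylic chloride.

Step 3
Reactants: 5 (5-chloropent-1-yn-1-yl)trimethylsilane; 6 (R)-β-butyrolactone
Product: 8 (3R)-3-methyl-8-(trimethylsilyl)oct-7-ynoic acid, via Grignard reagent 7 (not isolated)
Conditions: Mg, THF, reflux; CuBr·SMe2 (10 mol %), THF/Me2S, −30 °C, then 6, −30 → 0 °C; aq HCl
Reagents that add atoms: none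
Why: Copper-catalysed Grignard opening of a β-lactone by SN2 attack at the alkyl–oxygen carbon runs with inversion, so the (R)-lactone delivers the C7′ methyl stereocentre in the required sense together with a free carboxyl handle.

Step 4
Reactants: 8 (3R)-3-methyl-8-(trimethylsilyl)oct-7-ynoic acid
Product: 9 1,3-dioxoisoindolin-2-yl (3R)-3-methyl-8-(trimethylsilyl)oct-7-ynoate
Conditions: N-hydroxyphthalimide, DIC, DMAP (cat.), CH2Cl2, rt
Reagents that add atoms: N-hydroxyphthalimide, O=C1c2ccccc2C(=O)N1O
Why: Steglich-type carbodiimide esterification turns the acid into a redox-active N-acyloxyphthalimide without touching the β-stereocentre.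

Step 5
Reactants: 9 1,3-dioxoisoindolin-2-yl (3R)-3-methyl-8-(trimethylsilyl)oct-7-ynoate; 10 (S)-citronellyl bromide
Product: 13 trimethyl[(6S,10R)-6,10,14-trimethylpentadec-13-en-1-yn-1-yl]silane, via citronellylmagnesium bromide 11 (not isolated), via dicitronellylzinc 12 (not isolated)
Conditions: 10, Mg, THF; ZnCl2 (0.5 equiv per Grignard), THF, rt; then 9, NiCl2·glyme (20 mol %), 4,4′-di-tert-butyl-2,2′-bipyridine (40 mol %), 12 (2 equiv), THF/DMF, rt; aq NH4Cl/HCl
Reagents that add atoms: none
Why: In this nickel-catalysed decarboxylative alkyl–alkyl Negishi-type coupling of a redox-active ester with a dialkylzinc, single-electron fragmentation gives the primary C8′ radical, which alkylnickel captures to form C8′–C9′, while C7′ and C11′ (the latter bought with 10) are not reacting carbons and keep their configuration.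

Step 6
Reactants: 13 trimethyl[(6S,10R)-6,10,14-trimethylpentadec-13-en-1-yn-1-yl]silane
Product: 14 (4R,8S)-4,8-dimethyl-13-(trimethylsilyl)tridec-12-yn-1-ol
Conditions: O3, CH2Cl2/MeOH, −78 °C (Sudan III end point); NaBH4, −78 °C → rt
Reagents that add atoms: ozone, [O-][O+]=O
Why: Chemoselective ozonolysis with reductive work-up cleaves the electron-rich trisubstituted olefin much faster than the silyl-capped alkyne and leaves C(x) as a primary alcohol next to C13′.

Step 7
Reactants: 14 (4R,8S)-4,8-dimethyl-13-(trimethylsilyl)tridec-12-yn-1-ol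
Product: 15 (4R,8S)-4,8-dimethyltridec-12-yn-1-ol
Conditions: K2CO3 (cat.), MeOH, rt
Reagents that add atoms: none
Why: Base-catalysed methanolysis of the C(sp)–Si bond (protodesilylation) frees the terminal alkyne and touches nothing else.

Step 8
Reactants: 15 (4R,8S)-4,8-dimethyltridec-12-yn-1-ol; 4 2-(chloromethyl)-1,4-dimethoxy-3-methylnaphthalene
Product: 17 (4R,8S,12E)-14-(1,4-dimethoxy-3-methylnaphthalen-2-yl)-4,8,12-trimethyltetradec-12-en-1-ol, via alkenylalane 16 (not isolated)
Conditions: Me3Al (3.5 equiv), Cp2ZrCl2 (25 mol %), CH2Cl2, 0 °C → rt; volatiles off, hexane/THF; 4, NiCl2(PPh3)2/n-BuLi (1:2, 5 mol % Ni), THF, rt; aq HCl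
Reagents that add atoms: trimethylaluminium, C[Al](C)C
Why: Zirconium-catalysed syn-methylalumination of the terminal alkyne (hydroxyl masked in situ as its aluminium alkoxide) fixes the E C2′=C3′ olefin, and the known nickel(0)-catalysed coupling of alkenylalanes with benzylic chlorides forms C1′–C2′ with retention.

Step 9
Reactants: 17 (4R,8S,12E)-14-(1,4-dimethoxy-3-methylnaphthalen-2-yl)-4,8,12-trimethyltetradec-12-en-1-ol
Product: 18 (4R,8S,12E)-14-(1,4-dimethoxy-3-methylnaphthalen-2-yl)-4,8,12-trimethyltetradec-12-enoic acid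
Conditions: TPAP (10 mol %), NMO·H2O (10 equiv), MeCN/CH2Cl2, rt
Reagents that add atoms: water (from NMO monohydrate), O
Why: Ley–Griffith oxidation run with NMO monohydrate carries the primary alcohol through the aldehyde hydrate to the acid under neutral conditions that should spare the trisubstituted olefin and the electron-rich arene.

Step 10
Reactants: 18 (4R,8S,12E)-14-(1,4-dimethoxy-3-methylnaphthalen-2-yl)-4,8,12-trimethyltetradec-12-enoic acid
Product: 19 1,3-dioxoisoindolin-2-yl (4R,8S,12E)-14-(1,4-dimethoxy-3-methylnaphthalen-2-yl)-4,8,12-trimethyltetradec-12-enoate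
Conditions: N-hydroxyphthalimide, DIC, DMAP (cat.), CH2Cl2, rt
Reagents that add atoms: N-hydroxyphthalimide, O=C1c2ccccc2C(=O)N1O
Why: Steglich-type esterification installs the redox-active group that later turns C13′ into a radical centre.

Step 11
Reactants: 20 geranyl bromide; 21 1-(trimethylsilyl)propyne
Product: 23 [(5E)-6,10-dimethylundeca-5,9-dien-1-yn-1-yl]trimethylsilane, via lithiated silylpropyne 22 (not isolated)
Conditions: 21, n-BuLi, THF, −20 °C; 20, −78 °C → rt
Reagents that add atoms: none
Why: SN2 alkylation of the propargylic lithium reagent by the primary allylic bromide forms C16′–C17′, the silyl group steering attack to the propargyl rather than the allenyl terminus and the geranyl E-olefin being retained.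

Step 12
Reactants: 23 [(5E)-6,10-dimethylundeca-5,9-dien-1-yn-1-yl]trimethylsilane
Product: 24 (2E,6E)-2,6-dimethyl-11-(trimethylsilyl)undeca-2,6-dien-10-yn-1-ol
Conditions: SeO2 (cat.), t-BuOOH, salicylic acid (cat.), CH2Cl2, 0 °C → rt, stopped at partial conversion
Reagents that add atoms: tert-butyl hydroperoxide, CC(C)(C)OO (oxygen relayed by catalytic selenium dioxide, O=[Se]=O)
Why: Riley allylic oxidation (ene reaction, then [2,3]-shift) prefers the least hindered terminal isopropylidene unit and oxidises only its E-methyl group, which gives the E-allylic alcohol at C24′.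

Step 13
Reactants: 24 (2E,6E)-2,6-dimethyl-11-(trimethylsilyl)undeca-2,6-dien-10-yn-1-ol
Product: 25 (2E,6E)-2,6-dimethyl-11-(trimethylsilyl)undeca-2,6-dien-10-yn-1-yl acetate
Conditions: Ac2O, pyridine, DMAP (cat.), CH2Cl2, 0 °C → rt
Reagents that add atoms: acetic anhydride, CC(=O)OC(C)=O
Why: Simple O-acylation gives a stable allylic leaving group without risk to the olefin geometry.

Step 14
Reactants: 10 (S)-citronellyl bromide
Product: 26 (3S)-1-bromo-3,7-dimethyloctane
Conditions: H2 (1 atm), PtO2 (cat.), EtOAc, rt
Reagents that add atoms: none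
Why: Heterogeneous hydrogenation saturates the trisubstituted olefin, the stereocentre lies too far from it to be scrambled by isomerisation, and the primary bromide is inert under neutral conditions.

Step 15
Reactants: 26 (3S)-1-bromo-3,7-dimethyloctane; 25 (2E,6E)-2,6-dimethyl-11-(trimethylsilyl)undeca-2,6-dien-10-yn-1-yl acetate
Product: 28 trimethyl[(5E,9E,14S)-6,10,14,18-tetramethylnonadeca-5,9-dien-1-yn-1-yl]silane, via Grignard reagent 27 (not isolated)
Conditions: 26, Mg, THF; 25, Li2CuCl4 (5 mol %), THF, −20 → 0 °C, rapid Grignard addition; aq NH4Cl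
Reagents that add atoms: none
Why: Kochi-type copper-catalysed allyl–alkyl coupling under dialkylcuprate conditions substitutes at the primary α-carbon with retention of the E geometry, forming C24′–C25′ and bringing in the C27′ stereocentre from 26.

Step 16
Reactants: 28 trimethyl[(5E,9E,14S)-6,10,14,18-tetramethylnonadeca-5,9-dien-1-yn-1-yl]silane
Product: 29 (5E,9E,14S)-6,10,14,18-tetramethylnonadeca-5,9-dien-1-yne
Conditions: K2CO3 (cat.), MeOH/THF, rt
Reagents that add atoms: none
Why: Base-catalysed protodesilylation frees the terminal alkyne needed for carbometalation.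

Step 17
Reactants: 29 (5E,9E,14S)-6,10,14,18-tetramethylnonadeca-5,9-dien-1-yne; 19 1,3-dioxoisoindolin-2-yl (4R,8S,12E)-14-(1,4-dimethoxy-3-methylnaphthalen-2-yl)-4,8,12-trimethyltetradec-12-enoate
Product: 32 1,4-dimethoxy-2-methyl-3-[(2E,7S,11R,14E,18E,22E,27S)-3,7,11,15,19,23,27,31-octamethyldotriaconta-2,14,18,22-tetraen-1-yl]naphthalene, via alkenylalane 30 (not isolated), via alkenylzinc chloride 31 (not isolated)
Conditions: 29 (1.8 equiv), Me3Al, Cp2ZrCl2 (20 mol %), CH2Cl2, 0 °C → rt; volatiles off in vacuo, hexane extraction, THF; ZnCl2 (THF), 0 °C → rt; then 19 (1.0 equiv), Ni(acac)2 (10 mol %), 2,2′-bipyridine (10 mol %), THF/DMF, rt; aq HCl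
Reagents that add atoms: trimethylaluminium, C[Al](C)C
Why: Proposed new method: Zirconocene-catalysed syn-methylalumination of the terminal alkyne of 29 places CH3 on C15′ and aluminium on C14′ on the same side, and exchange with ZnCl2 passes the alkenyl group on with retention to give 31. A bipyridine-ligated alkenylnickel(I) species then transfers one electron to the N-acyloxyphthalimide of 19, phthalimide anion and CO2 depart, the primary C13′ radical is trapped by alkenylnickel(II), and reductive elimination from nickel(III) forges C13′–C14′. The closest known reaction types are the nickel-catalysed decarboxylative alkenylation of redox-active esters with preformed alkenylzinc reagents and the nickel- or palladium-catalysed coupling of carboalumination-derived alkenylalanes with zinc salts as relay; new is only that the alane-derived zinc reagent is fed directly to a redox-active ester, so that one flask adds the C15′ methyl group, sets the olefin and joins the two halves. No ring is closed and no sp3 stereocentre is created: the single new stereoelement, the E C14′=C15′ olefin, is controlled by the syn carbometalation and by stereoretentive transmetalation and reductive elimination, and C11′, two carbons from the radical site, cannot epimerise. The step needs alkenyl rather than methyl transfer, which the faster sp2 transmetalation and the removal of excess Me3Al in vacuo before zinc is added should secure, and it needs the internal olefins of 29 to stay out of the carbometalation, which their trisubstitution secures. It also needs radical capture to outrun cyclisation and hydrogen transfer, which the substrate secures because the nearest π-bond of 19, C2′=C3′, lies ten carbons from C13′ and the arene is carried as the redox-inert dimethyl ether.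

Step 18
Reactants: 32 1,4-dimethoxy-2-methyl-3-[(2E,7S,11R,14E,18E,22E,27S)-3,7,11,15,19,23,27,31-octamethyldotriaconta-2,14,18,22-tetraen-1-yl]naphthalene
Product: 33 2-methyl-3-[(2E,7S,11R,14E,18E,22E,27S)-3,7,11,15,19,23,27,31-octamethyldotriaconta-2,14,18,22-tetraen-1-yl]naphthalene-1,4-dione (target)
Conditions: (NH4)2Ce(NO3)6 (2.5 equiv), MeCN/H2O/CH2Cl2, 0 °C, short contact time
Reagents that add atoms: water, O
Why: Oxidative demethylation of a hydroquinone dimethyl ether with ceric ammonium nitrate is the standard end-game for prenylated naphthoquinones and should leave the isolated trisubstituted olefins and all three stereocentres untouched.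

## Compound list

1 | menadione (2-methylnaphthalene-1,4-dione) | CC1=CC(=O)c2ccccc2C1=O | starting material
2 | menadiol (2-methylnaphthalene-1,4-diol) | Cc1cc(O)c2ccccc2c1O | intermediate
3 | 1,4-dimethoxy-2-methylnaphthalene | COc1cc(C)c(OC)c2ccccc12 | intermediate
4 | 2-(chloromethyl)-1,4-dimethoxy-3-methylnaphthalene | COc1c(C)c(CCl)c(OC)c2ccccc12 | intermediate
5 | (5-chloropent-1-yn-1-yl)trimethylsilane | C[Si](C)(C)C#CCCCCl | starting material
6 | (R)-β-butyrolactone [(4R)-4-methyloxetan-2-one] | C[C@@H]1CC(=O)O1 | starting material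
7 | [5-(trimethylsilyl)pent-4-yn-1-yl]magnesium chloride | C[Si](C)(C)C#CCCC[Mg]Cl | intermediate
8 | (3R)-3-methyl-8-(trimethylsilyl)oct-7-ynoic acid | C[Si](C)(C)C#CCCC[C@@H](C)CC(=O)O | intermediate
9 | 1,3-dioxoisoindolin-2-yl (3R)-3-methyl-8-(trimethylsilyl)oct-7-ynoate | C[Si](C)(C)C#CCCC[C@@H](C)CC(=O)ON1C(=O)c2ccccc2C1=O | intermediate
10 | (S)-citronellyl bromide [(6S)-8-bromo-2,6-dimethyloct-2-ene] | BrCC[C@@H](C)CCC=C(C)C | starting material
11 | [(3S)-3,7-dimethyloct-6-en-1-yl]magnesium bromide | Br[Mg]CC[C@@H](C)CCC=C(C)C | intermediate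
12 | bis[(3S)-3,7-dimethyloct-6-en-1-yl]zinc | CC(C)=CCC[C@H](C)CC[Zn]CC[C@@H](C)CCC=C(C)C | intermediate
13 | trimethyl[(6S,10R)-6,10,14-trimethylpentadec-13-en-1-yn-1-yl]silane | C[Si](C)(C)C#CCCC[C@@H](C)CCC[C@@H](C)CCC=C(C)C | intermediate
14 | (4R,8S)-4,8-dimethyl-13-(trimethylsilyl)tridec-12-yn-1-ol | C[Si](C)(C)C#CCCC[C@@H](C)CCC[C@@H](C)CCCO | intermediate
15 | (4R,8S)-4,8-dimethyltridec-12-yn-1-ol | C#CCCC[C@@H](C)CCC[C@@H](C)CCCO | intermediate
16 | dimethyl{(1E,6S,10R)-13-[(dimethylalumanyl)oxy]-2,6,10-trimethyltridec-1-en-1-yl}alumane | C[Al](C)/C=C(\C)CCC[C@@H](C)CCC[C@@H](C)CCCO[Al](C)C | intermediate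
17 | (4R,8S,12E)-14-(1,4-dimethoxy-3-methylnaphthalen-2-yl)-4,8,12-trimethyltetradec-12-en-1-ol | COc1c(C)c(C/C=C(\C)CCC[C@@H](C)CCC[C@@H](C)CCCO)c(OC)c2ccccc12 | intermediate
18 | (4R,8S,12E)-14-(1,4-dimethoxy-3-methylnaphthalen-2-yl)-4,8,12-trimethyltetradec-12-enoic acid | COc1c(C)c(C/C=C(\C)CCC[C@@H](C)CCC[C@@H](C)CCC(=O)O)c(OC)c2ccccc12 | intermediate
19 | 1,3-dioxoisoindolin-2-yl (4R,8S,12E)-14-(1,4-dimethoxy-3-methylnaphthalen-2-yl)-4,8,12-trimethyltetradec-12-enoate | COc1c(C)c(C/C=C(\C)CCC[C@@H](C)CCC[C@@H](C)CCC(=O)ON3C(=O)c4ccccc4C3=O)c(OC)c2ccccc12 | intermediate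
20 | geranyl bromide [(2E)-1-bromo-3,7-dimethylocta-2,6-diene] | CC(C)=CCC/C(C)=C/CBr | starting material
21 | 1-(trimethylsilyl)propyne | CC#C[Si](C)(C)C | starting material
22 | [3-(trimethylsilyl)prop-2-yn-1-yl]lithium | [Li]CC#C[Si](C)(C)C | intermediate
23 | [(5E)-6,10-dimethylundeca-5,9-dien-1-yn-1-yl]trimethylsilane | C[Si](C)(C)C#CCC/C=C(\C)CCC=C(C)C | intermediate
24 | (2E,6E)-2,6-dimethyl-11-(trimethylsilyl)undeca-2,6-dien-10-yn-1-ol | C[Si](C)(C)C#CCC/C=C(\C)CC/C=C(\C)CO | intermediate
25 | (2E,6E)-2,6-dimethyl-11-(trimethylsilyl)undeca-2,6-dien-10-yn-1-yl acetate | C[Si](C)(C)C#CCC/C=C(\C)CC/C=C(\C)COC(C)=O | intermediate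
26 | (3S)-1-bromo-3,7-dimethyloctane | BrCC[C@@H](C)CCCC(C)C | intermediate
27 | [(3S)-3,7-dimethyloctyl]magnesium bromide | Br[Mg]CC[C@@H](C)CCCC(C)C | intermediate
28 | trimethyl[(5E,9E,14S)-6,10,14,18-tetramethylnonadeca-5,9-dien-1-yn-1-yl]silane | C[Si](C)(C)C#CCC/C=C(\C)CC/C=C(\C)CCC[C@@H](C)CCCC(C)C | intermediate
29 | (5E,9E,14S)-6,10,14,18-tetramethylnonadeca-5,9-dien-1-yne | C#CCC/C=C(\C)CC/C=C(\C)CCC[C@@H](C)CCCC(C)C | intermediate
30 | dimethyl[(1E,5E,9E,14S)-2,6,10,14,18-pentamethylnonadeca-1,5,9-trien-1-yl]alumane | C[Al](C)/C=C(\C)CC/C=C(\C)CC/C=C(\C)CCC[C@@H](C)CCCC(C)C | intermediate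
31 | chloro[(1E,5E,9E,14S)-2,6,10,14,18-pentamethylnonadeca-1,5,9-trien-1-yl]zinc | Cl[Zn]/C=C(\C)CC/C=C(\C)CC/C=C(\C)CCC[C@@H](C)CCCC(C)C | intermediate
32 | 1,4-dimethoxy-2-methyl-3-[(2E,7S,11R,14E,18E,22E,27S)-3,7,11,15,19,23,27,31-octamethyldotriaconta-2,14,18,22-tetraen-1-yl]naphthalene | COc1c(C)c(C/C=C(\C)CCC[C@@H](C)CCC[C@@H](C)CC/C=C(\C)CC/C=C(\C)CC/C=C(\C)CCC[C@@H](C)CCCC(C)C)c(OC)c2ccccc12 | intermediate
33 | 2-methyl-3-[(2E,7S,11R,14E,18E,22E,27S)-3,7,11,15,19,23,27,31-octamethyldotriaconta-2,14,18,22-tetraen-1-yl]naphthalene-1,4-dione | CC1=C(C/C=C(\C)CCC[C@@H](C)CCC[C@@H](C)CC/C=C(\C)CC/C=C(\C)CC/C=C(\C)CCC[C@@H](C)CCCC(C)C)C(=O)c2ccccc2C1=O | target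

## Step count and risks

Total step count: 18.
Longest linear sequence: 10 (steps 3, 4, 5, 6, 7, 8, 9, 10, 17, 18).

**Step 17.**
- Risk: residual methyl–aluminium or methyl–zinc species may transfer methyl instead of alkenyl.
- Risk: the Lewis-acidic aluminium by-product may consume the redox-active ester by carbonyl attack.
- Risk: the alkenyl metal may be protonated before it reaches nickel.
- Fallback: it sets out from 29 and 19 and comes back at 32. The methylalumination of 29 is quenched with I2 (THF, −30 °C) to give the isolable, aluminium-free (1E,5E,9E,14S)-1-iodo-2,6,10,14,18-pentamethylnonadeca-1,5,9-triene F1.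
- F1 and 19 are then joined as two electrophiles by the known nickel/bipyridine reductive decarboxylative alkenylation. This runs in an undivided cell with a sacrificial Mg anode, a carbon cathode and AgNO3 additive in DMF at rt. It needs no organometallic nucleophile and is established for the CH2–CH=C(CH3) junctions of oligoprenoids.

**Step 5.**
- Risk: in a primary–primary coupling the C8′ radical may be lost by hydrogen abstraction or by slow 6-exo attack on the silylalkyne.
- Risk: the alkylnickel may decay by β-hydride elimination or homocoupling.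
- Fallback: it sets out from 9 (with Grignard reagent 11 made from 10) and comes back at 13. Visible-light iododecarboxylation of 9 (LiI, PPh3 cat., blue light, acetone) should give [(6R)-7-iodo-6-methylhept-1-yn-1-yl]trimethylsilane F2.
- F2 is then joined to 11 by polar Kochi-type copper catalysis (Li2CuCl4, THF/NMP, 0 °C) instead of a nickel radical process.

**Step 15.**
- Risk: attack at the γ-carbon (SN2′), erosion of the E geometry through a π-allylcopper species, or acyl attack of the Grignard reagent on the acetate may compete.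
- Fallback: it sets out from 25 and 26 and comes back at 28. Palladium-catalysed allylic sulfonylation of 25 (sodium p-toluenesulfinate, Pd(PPh3)4 cat., THF/MeOH) should give the linear sulfone trimethyl[(5E,9E)-6,10-dimethyl-11-(4-methylbenzenesulfonyl)undeca-5,9-dien-1-yn-1-yl]silane F3.
- The α-sulfonyl carbanion of F3 (n-BuLi, THF/DMPU, −78 °C) is alkylated by 26. This gives trimethyl[(5E,9E,14S)-6,10,14,18-tetramethyl-11-(4-methylbenzenesulfonyl)nonadeca-5,9-dien-1-yn-1-yl]silane F4, a mixture of epimers at the sulfone carbon.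
- Palladium-catalysed reductive desulfonylation (PdCl2(dppp) cat., LiEt3BH, THF, 0 °C) removes the sulfone with the olefin held in place and E.

## Further compounds

F1 | step 17 | (1E,5E,9E,14S)-1-iodo-2,6,10,14,18-pentamethylnonadeca-1,5,9-triene | I/C=C(\C)CC/C=C(\C)CC/C=C(\C)CCC[C@@H](C)CCCC(C)C
F2 | step 5 | [(6R)-7-iodo-6-methylhept-1-yn-1-yl]trimethylsilane | C[Si](C)(C)C#CCCC[C@@H](C)CI
F3 | step 15 | trimethyl[(5E,9E)-6,10-dimethyl-11-(4-methylbenzenesulfonyl)undeca-5,9-dien-1-yn-1-yl]silane | C[Si](C)(C)C#CCC/C=C(\C)CC/C=C(\C)CS(=O)(=O)c1ccc(C)cc1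
F4 | step 15 | trimethyl[(5E,9E,14S)-6,10,14,18-tetramethyl-11-(4-methylbenzenesulfonyl)nonadeca-5,9-dien-1-yn-1-yl]silane (epimers at C11) | C[Si](C)(C)C#CCC/C=C(\C)CC/C=C(\C)C(CC[C@@H](C)CCCC(C)C)S(=O)(=O)c1ccc(C)cc1
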